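**Retrosynthetic overview**

1. Target 35 ⇐ fluoride desilylation of its octa-TIPS ether 34. The biomimetic oxidative 8–8' coupling of ε-viniferin with resveratrol is deliberately not used.
2. 34 ⇐ tetrahydrofuran acetal 31: the C5 aryl enters last, by Grignard attack on the cyclic oxocarbenium ion anti to three cis aryl groups (4,5-trans). 31 ⇐ lactone 26 by aryl-cerium addition and ionic hydrogenation of the hemiketal (2,3-cis).
3. 26 ⇐ butenolide 25 by syn-hydrogenation anti to the C5 menthyloxy group. This one auxiliary centre sets C3/C4 (cis) and, by relay, all four tetrahydrofuran stereocentres.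
4. 25 ⇐ mucobromic acid, which supplies the four ring carbons and the ring oxygen at the right oxidation levels, by menthyl acetal formation and two site-selective Negishi couplings (C4, then C3).
5. The C3 aryl is bromide 15 ⇐ asymmetric [4+1] annulation of an o-quinone methide with a chiral sulfonium benzylide. Ring order: dihydrobenzofuran first (step 9); the oxygen five-ring comes ready-made as the butenolide (step 10) and is carried to the tetrahydrofuran (steps 13–15).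

The ylide (steps 8–9) is made from whichever enantiomer of isothiocineole 11 gives the (2R,3R)-dihydrobenzofuran. Assumption: the (5R)-acetal 19 is taken to be the epimer that crystallises; if that sense is the opposite, (+)-menthol is used and the route is otherwise unchanged.

Abbreviations in names: TIPS = triisopropylsilyl; Men = (1R,2S,5R)-menthyl; ArD = (2R,3R)-3-[3,5-bis(TIPS-oxy)phenyl]-6-(TIPS-oxy)-2-[4-(TIPS-oxy)phenyl]-2,3-dihydrobenzofuran-4-yl.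

**Route**

Step 1
Reactants: 1 5-bromoresorcinol
Product: 2 1-bromo-3,5-bis(TIPS-oxy)benzene
Conditions: TIPSCl (2.2 equiv), imidazole, DMF, 25 °C
Reagents that add atoms: triisopropylsilyl chloride, Cl[Si](C(C)C)(C(C)C)C(C)C
Why: Standard phenol silylation (silyl ether protection); TIPS aryl ethers survive the organometallic, palladium, H2 and cold BF3 steps and leave with fluoride at the end; no stereocentre.

Step 2
Reactants: 1 5-bromoresorcinol
Product: 3 2-bromo-4,6-dihydroxybenzaldehyde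
Conditions: POCl3, DMF, MeCN, −15 → 25 °C; then H2O, 50 °C
Reagents that add atoms: N,N-dimethylformamide, CN(C)C=O; water, O
Why: Vilsmeier–Haack formylation goes para to one hydroxyl and ortho to the other (as with orcinol), i.e. next to bromine, and the iminium salt is hydrolysed on work-up.

Step 3
Reactants: 3 2-bromo-4,6-dihydroxybenzaldehyde
Product: 4 2-bromo-6-hydroxy-4-(TIPS-oxy)benzaldehyde
Conditions: TIPSCl (1.05 equiv), imidazole, CH2Cl2, 0 °C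
Reagents that add atoms: triisopropylsilyl chloride, Cl[Si](C(C)C)(C(C)C)C(C)C
Why: Selective silylation: the 4-OH para to the formyl group is the more acidic and is free, while the 6-OH is held in a hydrogen bond to the carbonyl.

Step 4
Reactants: 4 2-bromo-6-hydroxy-4-(TIPS-oxy)benzaldehyde
Product: 5 3-bromo-2-formyl-5-(TIPS-oxy)phenyl tert-butyl carbonate
Conditions: Boc2O, DMAP (5 mol %), CH2Cl2, 25 °C
Reagents that add atoms: di-tert-butyl dicarbonate, CC(C)(C)OC(=O)OC(=O)OC(C)(C)C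
Why: DMAP-catalysed O-acylation of the phenol; the aryl carbonate is the trigger for low-temperature o-quinone methide release in step 9.

Step 5
Reactants: 2 1-bromo-3,5-bis(TIPS-oxy)benzene; 5 3-bromo-2-formyl-5-(TIPS-oxy)phenyl tert-butyl carbonate
Product: 7 rac-3-bromo-2-{[3,5-bis(TIPS-oxy)phenyl][(tert-butoxycarbonyl)oxy]methyl}-5-(TIPS-oxy)phenol, via aryl Grignard reagent 6 (not isolated)
Conditions: 2, Mg, THF, 40 °C; then 5, THF, −78 °C; AcOH, −78 °C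
Reagents that add atoms: none
Why: Grignard addition to the aldehyde, after which the magnesium alkoxide takes the Boc group from the neighbouring phenol oxygen (intramolecular O→O acyl transfer), so the cold quench gives a benzylic carbonate beside a free phenol; the carbinol centre is racemic and is erased in step 9.

Step 6
Reactants: 8 4-methylphenol
Product: 9 triisopropyl(4-methylphenoxy)silane
Conditions: TIPSCl, imidazole, DMF, 25 °C
Reagents that add atoms: triisopropylsilyl chloride, Cl[Si](C(C)C)(C(C)C)C(C)C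
Why: Standard phenol silylation; no stereocentre.

Step 7
Reactants: 9 triisopropyl(4-methylphenoxy)silane
Product: 10 [4-(bromomethyl)phenoxy]triisopropylsilane
Conditions: NBS, AIBN (cat.), PhCF3, 85 °C
Reagents that add atoms: N-bromosuccinimide, O=C1CCC(=O)N1Br
Why: Wohl–Ziegler radical bromination at the only benzylic position.

Step 8
Reactants: 10 [4-(bromomethyl)phenoxy]triisopropylsilane; 11 isothiocineole (single enantiomer)
Product: 12 4,7,7-trimethyl-6-[4-(TIPS-oxy)benzyl]-6-thiabicyclo[3.2.1]octan-6-ium triflate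
Conditions: LiOTf, CH2Cl2/H2O, 25 °C
Reagents that add atoms: lithium triflate, [Li+].[O-]S(=O)(=O)C(F)(F)F
Why: S-alkylation of the sulfide by the activated benzyl bromide, made irreversible by exchange to the non-nucleophilic triflate; alkylation on the open face of the bicyclic sulfide gives one sulfonium diastereomer.

Step 9
Reactants: 7 rac-3-bromo-2-{[3,5-bis(TIPS-oxy)phenyl][(tert-butoxycarbonyl)oxy]methyl}-5-(TIPS-oxy)phenol; 12 4,7,7-trimethyl-6-[4-(TIPS-oxy)benzyl]-6-thiabicyclo[3.2.1]octan-6-ium triflate (of the enantiomeric series that gives 15)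
Product: 15 (2R,3R)-4-bromo-3-[3,5-bis(TIPS-oxy)phenyl]-6-(TIPS-oxy)-2-[4-(TIPS-oxy)phenyl]-2,3-dihydrobenzofuran, via sulfonium ylide 13 (not isolated), via o-quinone methide 14 (not isolated)
Conditions: Cs2CO3 (2.5 equiv), CH2Cl2, −20 → 25 °C
Reagents that add atoms: none
Why: Proposed new method: base releases o-quinone methide 14 from 7 (phenoxide-driven 1,4-elimination of tert-butyl carbonate) and ylide 13 from 12; conjugate addition of the ylide to the exocyclic carbon and intramolecular SN2 displacement of the sulfide by the phenoxide (inversion at the ylide carbon) close the trans-dihydrobenzofuran, the sulfide fixing the ylide face (C2) and the anti betaine the C3 configuration; closest known reaction type: formal [4+1] annulation of o-quinone methides with sulfonium ylides, combined with chiral-sulfide Corey–Chaykovsky-type asymmetric epoxidation.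

Step 10
Reactants: 16 mucobromic acid; 17 (1R,2S,5R)-menthol
Product: 19 (5R)-3,4-dibromo-5-(Men-oxy)furan-2(5H)-one, via 5S acetal epimer 18 (not isolated)
Conditions: TsOH·H2O (cat.), toluene, reflux, Dean–Stark; crystallisation from hexane, mother liquor re-equilibrated
Reagents that add atoms: none
Why: Acid-catalysed acetalisation of the lactol (pseudo-acid) form of mucobromic acid; both C5 epimers form and interconvert under the acid while the (5R)-epimer crystallises (crystallisation-induced diastereomer transformation), which fixes the only auxiliary-controlled stereocentre.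

Step 11
Reactants: 2 1-bromo-3,5-bis(TIPS-oxy)benzene; 19 (5R)-3,4-dibromo-5-(Men-oxy)furan-2(5H)-one
Product: 22 (5R)-3-bromo-4-[3,5-bis(TIPS-oxy)phenyl]-5-(Men-oxy)furan-2(5H)-one, via aryllithium 20 (not isolated), via arylzinc chloride 21 (not isolated)
Conditions: 2, n-BuLi, THF, −78 °C; ZnCl2, −78 → 25 °C; then 19, Pd(PPh3)4 (3 mol %), THF, 25 → 45 °C
Reagents that add atoms: none
Why: Bromine–lithium exchange and transmetalation to zinc, then Negishi coupling; oxidative addition is faster at the β C–Br bond (C4, the vinylogous acyl bromide position) than at the α C–Br bond, as in the known C4-selective couplings of 3,4-dibromofuranones, and the base-free conditions leave the C5 acetal centre untouched.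

Step 12
Reactants: 15 (2R,3R)-4-bromo-3-[3,5-bis(TIPS-oxy)phenyl]-6-(TIPS-oxy)-2-[4-(TIPS-oxy)phenyl]-2,3-dihydrobenzofuran; 22 (5R)-3-bromo-4-[3,5-bis(TIPS-oxy)phenyl]-5-(Men-oxy)furan-2(5H)-one
Product: 25 (5R)-3-ArD-4-[3,5-bis(TIPS-oxy)phenyl]-5-(Men-oxy)furan-2(5H)-one, via aryllithium 23 (not isolated), via arylzinc chloride 24 (not isolated)
Conditions: 15, n-BuLi, THF, −78 °C; ZnCl2; then 22, Pd2(dba)3 (2.5 mol %), SPhos, THF, 60 °C
Reagents that add atoms: none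
Why: Negishi coupling of the hindered arylzinc with the remaining α-bromide under a bulky biarylphosphine ligand; no base is present, so neither the acetal centre nor the dihydrobenzofuran centres can epimerise.

Step 13
Reactants: 25 (5R)-3-ArD-4-[3,5-bis(TIPS-oxy)phenyl]-5-(Men-oxy)furan-2(5H)-one
Product: 26 (3S,4R,5R)-3-ArD-4-[3,5-bis(TIPS-oxy)phenyl]-5-(Men-oxy)dihydrofuran-2(3H)-one (all-cis)
Conditions: H2 (10 bar), 10% Pd/C, EtOAc, 25 °C
Reagents that add atoms: none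
Why: Heterogeneous catalytic hydrogenation adds both hydrogens syn from the face opposite the C5 menthyloxy group, so the C3 and C4 aryl groups end up cis to each other with (3S,4R) configuration; silyl ethers are inert to these conditions.

Step 14
Reactants: 26 (3S,4R,5R)-3-ArD-4-[3,5-bis(TIPS-oxy)phenyl]-5-(Men-oxy)dihydrofuran-2(3H)-one; 27 (4-bromophenoxy)triisopropylsilane
Product: 31 (2S,3S,4R,5R)-3-ArD-4-[3,5-bis(TIPS-oxy)phenyl]-5-(Men-oxy)-2-[4-(TIPS-oxy)phenyl]tetrahydrofuran, via aryllithium 28 (not isolated), via arylcerium dichloride 29 (not isolated), via hemiketal 30 (not isolated)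
Conditions: 27, n-BuLi, THF, −78 °C; CeCl3; then 26, −78 °C; H2O, 0 °C; then Et3SiH, BF3·OEt2, CH2Cl2, −78 °C
Reagents that add atoms: none
Why: The weakly basic organocerium adds to the α-aryl lactone without enolising it, and ionic hydrogenation of the hemiketal (lactol reduction as in C-aryl glycoside synthesis) delivers hydride to the 2-aryl oxocarbenium ion from the face opposite the three cis substituents at C3, C4 and C5, which places the new C2 aryl cis to the C3 aryl (2S); the less easily ionised C5 acetal survives at −78 °C.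

Step 15
Reactants: 31 (2S,3S,4R,5R)-3-ArD-4-[3,5-bis(TIPS-oxy)phenyl]-5-(Men-oxy)-2-[4-(TIPS-oxy)phenyl]tetrahydrofuran; 27 (4-bromophenoxy)triisopropylsilane
Product: 34 (2S,3S,4R,5S)-3-ArD-4-[3,5-bis(TIPS-oxy)phenyl]-2,5-bis[4-(TIPS-oxy)phenyl]tetrahydrofuran, via bromo ether 32 (not isolated), via aryl Grignard reagent 33 (not isolated)
Conditions: TMSBr (1.1 equiv), CH2Cl2, −40 °C; then 33 (from 27, Mg, THF), −78 → 0 °C
Reagents that add atoms: none
Why: TMSBr turns the menthyl acetal into the α-bromo ether, which the Grignard reagent substitutes through the cyclic oxocarbenium ion (α-halo ether coupling, C-glycosylation type) from the face opposite the three cis aryl groups, giving the 4,5-trans (5S) centre and releasing the auxiliary.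

Step 16
Reactants: 34 (2S,3S,4R,5S)-3-ArD-4-[3,5-bis(TIPS-oxy)phenyl]-2,5-bis[4-(TIPS-oxy)phenyl]tetrahydrofuran
Product: 35 target CNP0202577.3
Conditions: TBAF, AcOH (1:1, 10 equiv), THF, 0 → 25 °C
Reagents that add atoms: none
Why: Fluoride desilylation of all eight aryl silyl ethers; the acetic acid buffer keeps the phenols protonated, so the p-hydroxybenzylic ether centres (kinetic 2,3-cis arrangement) cannot open through quinone methides and epimerise.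

**Compound list**

1 | 5-bromoresorcinol | Oc1cc(O)cc(Br)c1 | starting material
2 | 1-bromo-3,5-bis(TIPS-oxy)benzene | Brc1cc(O[Si](C(C)C)(C(C)C)C(C)C)cc(O[Si](C(C)C)(C(C)C)C(C)C)c1 | intermediate
3 | 2-bromo-4,6-dihydroxybenzaldehyde | O=Cc1c(O)cc(O)cc1Br | intermediate
4 | 2-bromo-6-hydroxy-4-(TIPS-oxy)benzaldehyde | O=Cc1c(O)cc(O[Si](C(C)C)(C(C)C)C(C)C)cc1Br | intermediate
5 | 3-bromo-2-formyl-5-(TIPS-oxy)phenyl tert-butyl carbonate | O=Cc1c(OC(=O)OC(C)(C)C)cc(O[Si](C(C)C)(C(C)C)C(C)C)cc1Br | intermediate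
6 | [3,5-bis(TIPS-oxy)phenyl]magnesium bromide (formed in situ) | Br[Mg]c1cc(O[Si](C(C)C)(C(C)C)C(C)C)cc(O[Si](C(C)C)(C(C)C)C(C)C)c1 | intermediate
7 | rac-3-bromo-2-{[3,5-bis(TIPS-oxy)phenyl][(tert-butoxycarbonyl)oxy]methyl}-5-(TIPS-oxy)phenol | CC(C)(C)OC(=O)OC(c1cc(O[Si](C(C)C)(C(C)C)C(C)C)cc(O[Si](C(C)C)(C(C)C)C(C)C)c1)c1c(O)cc(O[Si](C(C)C)(C(C)C)C(C)C)cc1Br | intermediate
8 | 4-methylphenol | Cc1ccc(O)cc1 | starting material
9 | triisopropyl(4-methylphenoxy)silane | Cc1ccc(O[Si](C(C)C)(C(C)C)C(C)C)cc1 | intermediate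
10 | [4-(bromomethyl)phenoxy]triisopropylsilane | BrCc1ccc(O[Si](C(C)C)(C(C)C)C(C)C)cc1 | intermediate
11 | isothiocineole (4,7,7-trimethyl-6-thiabicyclo[3.2.1]octane; the structures of 11–13 do not show its hand) | CC1CCC2CC1SC2(C)C | starting material
12 | 4,7,7-trimethyl-6-[4-(TIPS-oxy)benzyl]-6-thiabicyclo[3.2.1]octan-6-ium triflate (one diastereomer at sulfur) | CC1CCC2CC1[S+](Cc1ccc(O[Si](C(C)C)(C(C)C)C(C)C)cc1)C2(C)C.[O-]S(=O)(=O)C(F)(F)F | intermediate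
13 | sulfonium 4-(TIPS-oxy)benzylide derived from 12 (formed in situ) | CC1CCC2CC1[S+]([CH-]c1ccc(O[Si](C(C)C)(C(C)C)C(C)C)cc1)C2(C)C | intermediate
14 | 5-bromo-6-[3,5-bis(TIPS-oxy)benzylidene]-3-(TIPS-oxy)cyclohexa-2,4-dien-1-one (o-quinone methide, formed in situ) | O=C1C=C(O[Si](C(C)C)(C(C)C)C(C)C)C=C(Br)C1=Cc1cc(O[Si](C(C)C)(C(C)C)C(C)C)cc(O[Si](C(C)C)(C(C)C)C(C)C)c1 | intermediate
15 | (2R,3R)-4-bromo-3-[3,5-bis(TIPS-oxy)phenyl]-6-(TIPS-oxy)-2-[4-(TIPS-oxy)phenyl]-2,3-dihydrobenzofuran (trans; ArD–Br) | Brc1cc(O[Si](C(C)C)(C(C)C)C(C)C)cc2c1[C@@H](c1cc(O[Si](C(C)C)(C(C)C)C(C)C)cc(O[Si](C(C)C)(C(C)C)C(C)C)c1)[C@H](c1ccc(O[Si](C(C)C)(C(C)C)C(C)C)cc1)O2 | intermediate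
16 | mucobromic acid (3,4-dibromo-5-hydroxyfuran-2(5H)-one) | OC1OC(=O)C(Br)=C1Br | starting material
17 | (1R,2S,5R)-menthol | C[C@@H]1CC[C@H]([C@@H](C1)O)C(C)C | starting material
18 | (5S)-3,4-dibromo-5-(Men-oxy)furan-2(5H)-one (equilibrating epimer) | O=C1O[C@H](O[C@@H]2C[C@H](C)CC[C@H]2C(C)C)C(Br)=C1Br | intermediate
19 | (5R)-3,4-dibromo-5-(Men-oxy)furan-2(5H)-one | O=C1O[C@@H](O[C@@H]2C[C@H](C)CC[C@H]2C(C)C)C(Br)=C1Br | intermediate
20 | [3,5-bis(TIPS-oxy)phenyl]lithium (formed in situ) | [Li]c1cc(O[Si](C(C)C)(C(C)C)C(C)C)cc(O[Si](C(C)C)(C(C)C)C(C)C)c1 | intermediate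
21 | [3,5-bis(TIPS-oxy)phenyl]zinc chloride (formed in situ) | Cl[Zn]c1cc(O[Si](C(C)C)(C(C)C)C(C)C)cc(O[Si](C(C)C)(C(C)C)C(C)C)c1 | intermediate
22 | (5R)-3-bromo-4-[3,5-bis(TIPS-oxy)phenyl]-5-(Men-oxy)furan-2(5H)-one | O=C1O[C@@H](O[C@@H]2C[C@H](C)CC[C@H]2C(C)C)C(c2cc(O[Si](C(C)C)(C(C)C)C(C)C)cc(O[Si](C(C)C)(C(C)C)C(C)C)c2)=C1Br | intermediate
23 | ArD–Li (4-lithio derivative of 15, formed in situ) | [Li]c1cc(O[Si](C(C)C)(C(C)C)C(C)C)cc2c1[C@@H](c1cc(O[Si](C(C)C)(C(C)C)C(C)C)cc(O[Si](C(C)C)(C(C)C)C(C)C)c1)[C@H](c1ccc(O[Si](C(C)C)(C(C)C)C(C)C)cc1)O2 | intermediate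
24 | ArD–ZnCl (formed in situ) | Cl[Zn]c1cc(O[Si](C(C)C)(C(C)C)C(C)C)cc2c1[C@@H](c1cc(O[Si](C(C)C)(C(C)C)C(C)C)cc(O[Si](C(C)C)(C(C)C)C(C)C)c1)[C@H](c1ccc(O[Si](C(C)C)(C(C)C)C(C)C)cc1)O2 | intermediate
25 | (5R)-3-ArD-4-[3,5-bis(TIPS-oxy)phenyl]-5-(Men-oxy)furan-2(5H)-one | O=C1O[C@@H](O[C@@H]2C[C@H](C)CC[C@H]2C(C)C)C(c2cc(O[Si](C(C)C)(C(C)C)C(C)C)cc(O[Si](C(C)C)(C(C)C)C(C)C)c2)=C1c1cc(O[Si](C(C)C)(C(C)C)C(C)C)cc2c1[C@@H](c1cc(O[Si](C(C)C)(C(C)C)C(C)C)cc(O[Si](C(C)C)(C(C)C)C(C)C)c1)[C@H](c1ccc(O[Si](C(C)C)(C(C)C)C(C)C)cc1)O2 | intermediate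
26 | (3S,4R,5R)-3-ArD-4-[3,5-bis(TIPS-oxy)phenyl]-5-(Men-oxy)dihydrofuran-2(3H)-one (all-cis) | O=C1O[C@@H](O[C@@H]2C[C@H](C)CC[C@H]2C(C)C)[C@@H](c2cc(O[Si](C(C)C)(C(C)C)C(C)C)cc(O[Si](C(C)C)(C(C)C)C(C)C)c2)[C@H]1c1cc(O[Si](C(C)C)(C(C)C)C(C)C)cc2c1[C@@H](c1cc(O[Si](C(C)C)(C(C)C)C(C)C)cc(O[Si](C(C)C)(C(C)C)C(C)C)c1)[C@H](c1ccc(O[Si](C(C)C)(C(C)C)C(C)C)cc1)O2 | intermediate
27 | (4-bromophenoxy)triisopropylsilane | Brc1ccc(O[Si](C(C)C)(C(C)C)C(C)C)cc1 | starting material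
28 | [4-(TIPS-oxy)phenyl]lithium (formed in situ) | [Li]c1ccc(O[Si](C(C)C)(C(C)C)C(C)C)cc1 | intermediate
29 | [4-(TIPS-oxy)phenyl]cerium dichloride (formed in situ) | Cl[Ce](Cl)c1ccc(O[Si](C(C)C)(C(C)C)C(C)C)cc1 | intermediate
30 | (3S,4R,5R)-3-ArD-4-[3,5-bis(TIPS-oxy)phenyl]-5-(Men-oxy)-2-[4-(TIPS-oxy)phenyl]tetrahydrofuran-2-ol (hemiketal, C2 epimers, used crude) | OC1(c2ccc(O[Si](C(C)C)(C(C)C)C(C)C)cc2)O[C@@H](O[C@@H]2C[C@H](C)CC[C@H]2C(C)C)[C@@H](c2cc(O[Si](C(C)C)(C(C)C)C(C)C)cc(O[Si](C(C)C)(C(C)C)C(C)C)c2)[C@H]1c1cc(O[Si](C(C)C)(C(C)C)C(C)C)cc2c1[C@@H](c1cc(O[Si](C(C)C)(C(C)C)C(C)C)cc(O[Si](C(C)C)(C(C)C)C(C)C)c1)[C@H](c1ccc(O[Si](C(C)C)(C(C)C)C(C)C)cc1)O2 | intermediate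
31 | (2S,3S,4R,5R)-3-ArD-4-[3,5-bis(TIPS-oxy)phenyl]-5-(Men-oxy)-2-[4-(TIPS-oxy)phenyl]tetrahydrofuran (C2, C3, C4, C5 substituents all cis) | CC(C)[Si](C(C)C)(C(C)C)Oc1ccc(cc1)[C@H]1O[C@@H](O[C@@H]2C[C@H](C)CC[C@H]2C(C)C)[C@@H](c2cc(O[Si](C(C)C)(C(C)C)C(C)C)cc(O[Si](C(C)C)(C(C)C)C(C)C)c2)[C@H]1c1cc(O[Si](C(C)C)(C(C)C)C(C)C)cc2c1[C@@H](c1cc(O[Si](C(C)C)(C(C)C)C(C)C)cc(O[Si](C(C)C)(C(C)C)C(C)C)c1)[C@H](c1ccc(O[Si](C(C)C)(C(C)C)C(C)C)cc1)O2 | intermediate
32 | (2S,3S,4R)-3-ArD-5-bromo-4-[3,5-bis(TIPS-oxy)phenyl]-2-[4-(TIPS-oxy)phenyl]tetrahydrofuran (α-bromo ether, C5 anomers, formed in situ) | CC(C)[Si](C(C)C)(C(C)C)Oc1ccc(cc1)[C@H]1OC(Br)[C@@H](c2cc(O[Si](C(C)C)(C(C)C)C(C)C)cc(O[Si](C(C)C)(C(C)C)C(C)C)c2)[C@H]1c1cc(O[Si](C(C)C)(C(C)C)C(C)C)cc2c1[C@@H](c1cc(O[Si](C(C)C)(C(C)C)C(C)C)cc(O[Si](C(C)C)(C(C)C)C(C)C)c1)[C@H](c1ccc(O[Si](C(C)C)(C(C)C)C(C)C)cc1)O2 | intermediate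
33 | [4-(TIPS-oxy)phenyl]magnesium bromide (formed in situ) | Br[Mg]c1ccc(O[Si](C(C)C)(C(C)C)C(C)C)cc1 | intermediate
34 | (2S,3S,4R,5S)-3-ArD-4-[3,5-bis(TIPS-oxy)phenyl]-2,5-bis[4-(TIPS-oxy)phenyl]tetrahydrofuran (octa-TIPS ether of the target) | CC(C)[Si](C(C)C)(C(C)C)Oc1ccc(cc1)[C@H]1O[C@H](c2ccc(O[Si](C(C)C)(C(C)C)C(C)C)cc2)[C@@H](c2cc(O[Si](C(C)C)(C(C)C)C(C)C)cc(O[Si](C(C)C)(C(C)C)C(C)C)c2)[C@H]1c1cc(O[Si](C(C)C)(C(C)C)C(C)C)cc2c1[C@@H](c1cc(O[Si](C(C)C)(C(C)C)C(C)C)cc(O[Si](C(C)C)(C(C)C)C(C)C)c1)[C@H](c1ccc(O[Si](C(C)C)(C(C)C)C(C)C)cc1)O2 | intermediate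
35 | CNP0202577.3: 5-[(2R,3R)-4-[(2S,3S,4R,5S)-4-(3,5-dihydroxyphenyl)-2,5-bis(4-hydroxyphenyl)oxolan-3-yl]-6-hydroxy-2-(4-hydroxyphenyl)-2,3-dihydro-1-benzofuran-3-yl]benzene-1,3-diol | Oc1ccc([C@H]2O[C@H](c3ccc(O)cc3)[C@@H](c3cc(O)cc(O)c3)[C@H]2c2cc(O)cc3c2[C@@H](c2cc(O)cc(O)c2)[C@H](c2ccc(O)cc2)O3)cc1 | target

**Totals and risk**

Total step count: 16. Longest linear sequence: 10 steps (steps 2, 3, 4, 5, 9, 12, 13, 14, 15, 16, from 5-bromoresorcinol).

The three steps most likely to fail: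

Step 9. The chiral benzylide/o-quinone methide [4+1] annulation has no direct precedent. The quinone methide is congested by the neighbouring bromine, and both the trans/cis ratio and the ee are uncertain. Fallback: this sets out from 7 and 10 and gives up asymmetric induction. Bromide 10 is quaternised with tetrahydrothiophene and LiOTf to the achiral 1-[4-(TIPS-oxy)benzyl]tetrahydrothiophen-1-ium triflate F1. With Cs2CO3 in CH2Cl2 its small, unhindered ylide, tetrahydrothiophenium 4-(TIPS-oxy)benzylide F2, adds to o-quinone methide 14 released from 7. This gives the racemic trans-dihydrobenzofuran, that is 15 together with its (2S,3S)-enantiomer F3. Preparative chromatography on a chiral stationary phase separates the two, and the route is rejoined at 15.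

Step 13. Hydrogenation of a tetrasubstituted, doubly arylated butenolide may stall, or may hydrogenolyse the allylic acetal or the benzylic dihydrobenzofuran C–O bond. Fallback: this sets out from 25 and delivers hydride and proton in separate events instead of H2. A copper hydride conjugate reduction (Cu(OAc)2 cat., 1,2-bis(diphenylphosphino)benzene, tetramethyldisiloxane, t-BuOH, toluene) puts hydride on C4 anti to the menthyloxy group. The α-centre then settles to the 3,4-trans lactone, (3R,4R,5R)-3-epi-26 F4. LiN(SiMe3)2 in THF at −78 °C converts this into the lithium enolate F5. Kinetic protonation with 2,6-di-tert-butylphenol from the face opposite the C4 aryl group gives the all-cis lactone, and the route is rejoined at 26.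

Step 14. Three things can go wrong: residual enolisation and C3 epimerisation of the α-aryl lactone, ring-opening of hemiketal 30 with loss of menthol, and over-reduction of the C5 acetal. Fallback: this sets out from 25 and uses aryllithium 28, made from 27 as in step 14, so that no enolisable lactone ever meets the aryl nucleophile. Aryllithium 28 adds 1,2 to the butenolide carbonyl to give the unsaturated hemiketal (5R)-3-ArD-4-[3,5-bis(TIPS-oxy)phenyl]-5-(Men-oxy)-2-[4-(TIPS-oxy)phenyl]-2,5-dihydrofuran-2-ol F6. Et3SiH/BF3·OEt2 at −78 °C reduces the conjugated oxocarbenium ion trans to the C5 menthyloxy group, giving the (2R,5R)-2,5-dihydrofuran F7. Hydrogenation over Pd/C then takes place from the face opposite both the C2 aryl and the C5 menthyloxy groups, and the route is rejoined at 31.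

**Further compounds**

F1 | step 9 | 1-[4-(TIPS-oxy)benzyl]tetrahydrothiophen-1-ium triflate | C1CC[S+](C1)Cc1ccc(O[Si](C(C)C)(C(C)C)C(C)C)cc1.[O-]S(=O)(=O)C(F)(F)F
F2 | step 9 | tetrahydrothiophenium 4-(TIPS-oxy)benzylide | C1CC[S+](C1)[CH-]c1ccc(O[Si](C(C)C)(C(C)C)C(C)C)cc1
F3 | step 9 | (2S,3S)-4-bromo-3-[3,5-bis(TIPS-oxy)phenyl]-6-(TIPS-oxy)-2-[4-(TIPS-oxy)phenyl]-2,3-dihydrobenzofuran (enantiomer of 15) | Brc1cc(O[Si](C(C)C)(C(C)C)C(C)C)cc2c1[C@H](c1cc(O[Si](C(C)C)(C(C)C)C(C)C)cc(O[Si](C(C)C)(C(C)C)C(C)C)c1)[C@@H](c1ccc(O[Si](C(C)C)(C(C)C)C(C)C)cc1)O2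
F4 | step 13 | (3R,4R,5R)-3-ArD-4-[3,5-bis(TIPS-oxy)phenyl]-5-(Men-oxy)dihydrofuran-2(3H)-one (3-epimer of 26) | O=C1O[C@@H](O[C@@H]2C[C@H](C)CC[C@H]2C(C)C)[C@@H](c2cc(O[Si](C(C)C)(C(C)C)C(C)C)cc(O[Si](C(C)C)(C(C)C)C(C)C)c2)[C@@H]1c1cc(O[Si](C(C)C)(C(C)C)C(C)C)cc2c1[C@@H](c1cc(O[Si](C(C)C)(C(C)C)C(C)C)cc(O[Si](C(C)C)(C(C)C)C(C)C)c1)[C@H](c1ccc(O[Si](C(C)C)(C(C)C)C(C)C)cc1)O2
F5 | step 13 | lithium enolate of F4 ((4S,5R)-2-lithiooxy-3-ArD-4-[3,5-bis(TIPS-oxy)phenyl]-5-(Men-oxy)-4,5-dihydrofuran) | [Li]OC1=C(c2cc(O[Si](C(C)C)(C(C)C)C(C)C)cc3c2[C@@H](c2cc(O[Si](C(C)C)(C(C)C)C(C)C)cc(O[Si](C(C)C)(C(C)C)C(C)C)c2)[C@H](c2ccc(O[Si](C(C)C)(C(C)C)C(C)C)cc2)O3)[C@H](c2cc(O[Si](C(C)C)(C(C)C)C(C)C)cc(O[Si](C(C)C)(C(C)C)C(C)C)c2)[C@H](O[C@@H]2C[C@H](C)CC[C@H]2C(C)C)O1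
F6 | step 14 | (5R)-3-ArD-4-[3,5-bis(TIPS-oxy)phenyl]-5-(Men-oxy)-2-[4-(TIPS-oxy)phenyl]-2,5-dihydrofuran-2-ol (C2 epimers) | OC1(c2ccc(O[Si](C(C)C)(C(C)C)C(C)C)cc2)O[C@@H](O[C@@H]2C[C@H](C)CC[C@H]2C(C)C)C(c2cc(O[Si](C(C)C)(C(C)C)C(C)C)cc(O[Si](C(C)C)(C(C)C)C(C)C)c2)=C1c1cc(O[Si](C(C)C)(C(C)C)C(C)C)cc2c1[C@@H](c1cc(O[Si](C(C)C)(C(C)C)C(C)C)cc(O[Si](C(C)C)(C(C)C)C(C)C)c1)[C@H](c1ccc(O[Si](C(C)C)(C(C)C)C(C)C)cc1)O2
F7 | step 14 | (2R,5R)-3-ArD-4-[3,5-bis(TIPS-oxy)phenyl]-5-(Men-oxy)-2-[4-(TIPS-oxy)phenyl]-2,5-dihydrofuran (2,5-cis) | CC(C)[Si](C(C)C)(C(C)C)Oc1ccc(cc1)[C@H]1O[C@@H](O[C@@H]2C[C@H](C)CC[C@H]2C(C)C)C(c2cc(O[Si](C(C)C)(C(C)C)C(C)C)cc(O[Si](C(C)C)(C(C)C)C(C)C)c2)=C1c1cc(O[Si](C(C)C)(C(C)C)C(C)C)cc2c1[C@@H](c1cc(O[Si](C(C)C)(C(C)C)C(C)C)cc(O[Si](C(C)C)(C(C)C)C(C)C)c1)[C@H](c1ccc(O[Si](C(C)C)(C(C)C)C(C)C)cc1)O2
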